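**Retrosynthetic overview**

- The target is traced back, through benzyl hydrogenolysis, two O-sulfations and removal of a MOM and a silyl group, to a 4′-O-benzyl flavone with 3-OMOM, free 5-OH and 7-OSi(i-Pr)3.
- The feature the plan rests on: ring A (C4a, C5, C6, C7, C8, C8a), with a free chelated 5-OH and a separately masked 7-oxygen, is fused to ring C (O1, C2, C3, C4, C4a, C8a), a 2-aryl-3-oxy-4-pyranone whose atoms map onto kojic acid.
- Key disconnection: C5–C6, C7–C8 and C5–C4a. Ring A is grown last on the finished ring C by Wolff rearrangement of a pyranonyl diazomethyl ketone to a ketene, [2+2] addition of (triisopropylsilyloxy)acetylene, 4π opening and 6π electrocyclization.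
- The diazoketone comes from the pyranone-2-carboxylic acid, this from a Suzuki coupling (C2–C1′ bond) on 6-bromo-5-O-MOM kojic acid, and this from kojic acid; the alkyne comes from lithium ethynolate and i-Pr3SiOTf.
- Ring order: ring C is bought as kojic acid, ring B is attached by cross-coupling, ring A is closed in the key step.

Key step: step 7

Assumption: the sulfate half-esters 20 and 21 are written as the neutral acids, as the target is drawn; in the flask they are handled as triethylammonium or sodium salts, and the free acid is released only by a final pass through a cold H+-form resin.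

**Route**

Step 1
Reactants: 1 kojic acid (5-hydroxy-2-(hydroxymethyl)-4H-pyran-4-one)
Product: 2 2-bromo-3-hydroxy-6-(hydroxymethyl)-4H-pyran-4-one (6-bromokojic acid)
Conditions: NBS (1.05 equiv), DMF, 0 °C to rt, dark
Reagents that add atoms: N-bromosuccinimide, O=C1CCC(=O)N1Br
Why: Electrophilic bromination of an enol: C6 is the β-carbon of the 5-hydroxy enol and the usual site of electrophilic substitution in kojic acid, so one equivalent of NBS should give the 6-bromide.

Step 2
Reactants: 2 2-bromo-3-hydroxy-6-(hydroxymethyl)-4H-pyran-4-one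
Product: 3 2-bromo-6-(hydroxymethyl)-3-(methoxymethoxy)-4H-pyran-4-one
Conditions: MOMCl (1.05 equiv), K2CO3, acetone, 0 °C to rt
Reagents that add atoms: chloromethyl methyl ether, COCCl
Why: Williamson-type O-alkylation: K2CO3 deprotonates only the acidic enolic hydroxyl, whose potassium salt should take up the single equivalent of MOMCl while the neutral primary alcohol stays free.

Step 3
Reactants: 3 2-bromo-6-(hydroxymethyl)-3-(methoxymethoxy)-4H-pyran-4-one; 4 [4-(benzyloxy)-3-methoxyphenyl]boronic acid
Product: 5 2-[4-(benzyloxy)-3-methoxyphenyl]-6-(hydroxymethyl)-3-(methoxymethoxy)-4H-pyran-4-one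
Conditions: Pd(dppf)Cl2 (5 mol %), K3PO4, 1,4-dioxane/H2O (5:1), 80 °C
Reagents that add atoms: none
Why: Suzuki–Miyaura coupling: the C–Br bond of the β-bromo enone is activated for oxidative addition to the zerovalent palladium formed in situ and should couple with the electron-rich arylboronic acid under a mild phosphate base, which also limits addition–elimination of hydroxide at the bromine-bearing carbon.

Step 4
Reactants: 5 2-[4-(benzyloxy)-3-methoxyphenyl]-6-(hydroxymethyl)-3-(methoxymethoxy)-4H-pyran-4-one
Product: 6 6-[4-(benzyloxy)-3-methoxyphenyl]-5-(methoxymethoxy)-4-oxo-4H-pyran-2-carboxylic acid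
Conditions: TEMPO (0.2 equiv), PhI(OAc)2 (2.2 equiv), MeCN/H2O (1:1), rt
Reagents that add atoms: water, O
Why: Oxoammonium (TEMPO) oxidation: the activated primary alcohol is oxidised to the aldehyde, whose hydrate is oxidised on to the acid in aqueous acetonitrile, under near-neutral conditions that should spare the MOM acetal, the benzyl ether and the electron-rich arene.

Step 5
Reactants: 6 6-[4-(benzyloxy)-3-methoxyphenyl]-5-(methoxymethoxy)-4-oxo-4H-pyran-2-carboxylic acid
Product: 8 6-[4-(benzyloxy)-3-methoxyphenyl]-2-(diazoacetyl)-5-(methoxymethoxy)-4H-pyran-4-one, via mixed carbonic anhydride 7 (not isolated)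
Conditions: i-BuOCOCl, N-methylmorpholine, THF, −15 °C; then CH2N2, Et2O, −15 °C to rt
Reagents that add atoms: diazomethane, C=[N+]=[N-]
Why: Acylation of diazomethane (first stage of the Arndt–Eistert sequence): the mixed carbonic anhydride activates the acid without hydrogen chloride so the MOM acetal survives, and diazomethane should attack the more electrophilic pyranoyl carbonyl to give the diazomethyl ketone faster than it adds to the quasi-aromatic pyranone.

Step 6
Reactants: 9 acetylene; 10 triisopropylsilyl trifluoromethanesulfonate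
Product: 13 (triisopropylsilyloxy)acetylene, via lithium acetylide 11 (not isolated), via lithium ethynolate 12 (not isolated)
Conditions: n-BuLi, THF, −78 °C; t-BuOOLi (from t-BuOOH and LiN(SiMe3)2), −78 to −10 °C; then 10, −78 to 0 °C
Reagents that add atoms: tert-butyl hydroperoxide, CC(C)(C)OO
Why: Oxidation of an acetylide by electrophilic oxygen transfer from lithium tert-butyl peroxide gives the ynolate, and the hard, bulky silyl triflate should silylate it at oxygen rather than carbon, a sequence known for substituted lithium acetylides and applied here to acetylene itself.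

Step 7
Reactants: 8 6-[4-(benzyloxy)-3-methoxyphenyl]-2-(diazoacetyl)-5-(methoxymethoxy)-4H-pyran-4-one; 13 (triisopropylsilyloxy)acetylene
Product: 17 2-[4-(benzyloxy)-3-methoxyphenyl]-5-hydroxy-3-(methoxymethoxy)-7-(triisopropylsilyloxy)-4H-chromen-4-one, via pyranonylketene 14 (not isolated), via siloxycyclobutenone 15 (not isolated), via dienylketene 16 (not isolated)
Conditions: 13 (2.5 equiv), degassed ClCH2CH2Cl, hν (medium-pressure Hg lamp, Pyrex filter, λ > 300 nm), rt; then 80 °C, dark
Reagents that add atoms: none
Why: Light expels N2 from 8 and the pyranonyl group shifts to the carbene carbon (Wolff rearrangement) to give ketene 14, which adds alkyne 13 in a [2+2] cycloaddition: the nucleophilic CH terminus of 13 bonds to the ketene carbonyl carbon (C5–C6) and the siloxy carbon to the former diazo carbon (C7–C8), giving cyclobutenone 15. At 80 °C 15 opens reversibly by 4π conrotatory cleavage of its C5–C8 bond to dienylketene 16, and the isomer with ketene and pyranone on the same side closes ring A by a thermal 6π disrotatory electrocyclization that forms C5–C4a; the C4a hydrogen then shifts to oxygen and gives the phenol. The closest known reaction type is the Danheiser benzannulation in its photochemical Wolff variant, established for α,β-unsaturated, aryl and hetaryl diazomethyl ketones with siloxyalkynes, in which the pyranone C2=C3 bond here takes the place of the enone or hetarene double bond. No stereocenter is formed (the one carbon stereocenter of racemic 15 is lost on ring opening). Three selectivities are needed: the regiochemistry of the [2+2] step is fixed by the polarisation of the siloxyalkyne, the ring closure can end only on the pyranone C–H carbon because the other neighbour of C8a is the ring oxygen, and the new 5-OH is held in a hydrogen bond to the C4 carbonyl and is therefore a poor trap for 14. Irradiation above 300 nm in degassed solvent and a dark heating stage limit photoreactions of the 4-pyranone and of the flavone, most of which forms only after the lamp is off.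

Step 8
Reactants: 17 2-[4-(benzyloxy)-3-methoxyphenyl]-5-hydroxy-3-(methoxymethoxy)-7-(triisopropylsilyloxy)-4H-chromen-4-one
Product: 18 2-[4-(benzyloxy)-3-methoxyphenyl]-5,7-dihydroxy-3-(methoxymethoxy)-4H-chromen-4-one
Conditions: TBAF, AcOH, THF, 0 °C
Reagents that add atoms: none
Why: Fluoride-induced desilylation: the aryl silyl ether is cleaved by acetic acid-buffered TBAF, conditions under which the MOM acetal, the benzyl ether and the chromone should be inert.

Step 9
Reactants: 18 2-[4-(benzyloxy)-3-methoxyphenyl]-5,7-dihydroxy-3-(methoxymethoxy)-4H-chromen-4-one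
Product: 19 2-[4-(benzyloxy)-3-methoxyphenyl]-3,5,7-trihydroxy-4H-chromen-4-one (4′-O-benzylisorhamnetin)
Conditions: 3 M HCl (aq), MeOH/THF, 50 °C
Reagents that add atoms: none
Why: Acid-catalysed acetal exchange: the MOM group is passed to methanol as dimethoxymethane under dilute acid, which should not cleave the aryl benzyl or aryl methyl ether.

Step 10
Reactants: 19 2-[4-(benzyloxy)-3-methoxyphenyl]-3,5,7-trihydroxy-4H-chromen-4-one
Product: 20 2-[4-(benzyloxy)-3-methoxyphenyl]-5-hydroxy-4-oxo-4H-chromene-3,7-diyl bis(hydrogen sulfate)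
Conditions: SO3·NEt3 (2.6 equiv), DMF/pyridine, 40 °C
Reagents that add atoms: sulfur trioxide–triethylamine complex, CC[N+](CC)(CC)S(=O)(=O)[O-]
Why: O-Sulfation of phenols with a sulfur trioxide–amine complex: the acidic 7-OH and the 3-OH should react, while the 5-OH, locked in a six-membered hydrogen bond to the C4 carbonyl, is the least reactive hydroxyl of a flavonol and should stay free when the reagent is held to a small excess.

Step 11
Reactants: 20 2-[4-(benzyloxy)-3-methoxyphenyl]-5-hydroxy-4-oxo-4H-chromene-3,7-diyl bis(hydrogen sulfate)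
Product: 21 isorhamnetin 3,7-di-O-sulfate (5-hydroxy-2-(4-hydroxy-3-methoxyphenyl)-4-oxo-4H-chromene-3,7-diyl bis(hydrogen sulfate))
Conditions: H2 (1 atm), Pd/C, MeOH, rt (on the triethylammonium salt); then cold H+-form ion-exchange resin
Reagents that add atoms: none
Why: Hydrogenolysis of the benzyl aryl ether over Pd/C: aryl sulfate monoester salts, the chromone C2=C3 bond and the aryl methyl ether should be stable to hydrogen at one atmosphere and room temperature.

**Compound list**

1 | kojic acid (5-hydroxy-2-(hydroxymethyl)-4H-pyran-4-one) | OCc1cc(=O)c(O)co1 | starting material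
2 | 2-bromo-3-hydroxy-6-(hydroxymethyl)-4H-pyran-4-one (6-bromokojic acid) | OCc1cc(=O)c(O)c(Br)o1 | intermediate
3 | 2-bromo-6-(hydroxymethyl)-3-(methoxymethoxy)-4H-pyran-4-one | OCc1cc(=O)c(OCOC)c(Br)o1 | intermediate
4 | [4-(benzyloxy)-3-methoxyphenyl]boronic acid | COc1cc(B(O)O)ccc1OCc1ccccc1 | starting material
5 | 2-[4-(benzyloxy)-3-methoxyphenyl]-6-(hydroxymethyl)-3-(methoxymethoxy)-4H-pyran-4-one | OCc1cc(=O)c(OCOC)c(-c2ccc(OCc3ccccc3)c(OC)c2)o1 | intermediate
6 | 6-[4-(benzyloxy)-3-methoxyphenyl]-5-(methoxymethoxy)-4-oxo-4H-pyran-2-carboxylic acid | OC(=O)c1cc(=O)c(OCOC)c(-c2ccc(OCc3ccccc3)c(OC)c2)o1 | intermediate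
7 | mixed anhydride of acid 6 with isobutyl hydrogen carbonate (not isolated) | CC(C)COC(=O)OC(=O)c1cc(=O)c(OCOC)c(-c2ccc(OCc3ccccc3)c(OC)c2)o1 | intermediate
8 | 6-[4-(benzyloxy)-3-methoxyphenyl]-2-(diazoacetyl)-5-(methoxymethoxy)-4H-pyran-4-one | [N-]=[N+]=CC(=O)c1cc(=O)c(OCOC)c(-c2ccc(OCc3ccccc3)c(OC)c2)o1 | intermediate
9 | acetylene | C#C | starting material
10 | triisopropylsilyl trifluoromethanesulfonate | CC(C)[Si](OS(=O)(=O)C(F)(F)F)(C(C)C)C(C)C | starting material
11 | lithium acetylide (not isolated) | [Li+].[C-]#C | intermediate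
12 | lithium ethynolate (not isolated) | [Li+].[O-]C#C | intermediate
13 | (triisopropylsilyloxy)acetylene | C#CO[Si](C(C)C)(C(C)C)C(C)C | intermediate
14 | [6-[4-(benzyloxy)-3-methoxyphenyl]-5-(methoxymethoxy)-4-oxo-4H-pyran-2-yl]ketene (not isolated) | O=C=Cc1cc(=O)c(OCOC)c(-c2ccc(OCc3ccccc3)c(OC)c2)o1 | intermediate
15 | 4-[6-[4-(benzyloxy)-3-methoxyphenyl]-5-(methoxymethoxy)-4-oxo-4H-pyran-2-yl]-3-(triisopropylsilyloxy)cyclobut-2-en-1-one, racemic (not isolated) | O=C1C=C(O[Si](C(C)C)(C(C)C)C(C)C)C1c1cc(=O)c(OCOC)c(-c2ccc(OCc3ccccc3)c(OC)c2)o1 | intermediate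
16 | 4-[6-[4-(benzyloxy)-3-methoxyphenyl]-5-(methoxymethoxy)-4-oxo-4H-pyran-2-yl]-3-(triisopropylsilyloxy)buta-1,3-dien-1-one, ketene and pyranone on the same side of the C3=C4 bond (not isolated) | O=C=C/C(O[Si](C(C)C)(C(C)C)C(C)C)=C\c1cc(=O)c(OCOC)c(-c2ccc(OCc3ccccc3)c(OC)c2)o1 | intermediate
17 | 2-[4-(benzyloxy)-3-methoxyphenyl]-5-hydroxy-3-(methoxymethoxy)-7-(triisopropylsilyloxy)-4H-chromen-4-one | COCOc1c(-c2ccc(OCc3ccccc3)c(OC)c2)oc2cc(O[Si](C(C)C)(C(C)C)C(C)C)cc(O)c2c1=O | intermediate
18 | 2-[4-(benzyloxy)-3-methoxyphenyl]-5,7-dihydroxy-3-(methoxymethoxy)-4H-chromen-4-one | COCOc1c(-c2ccc(OCc3ccccc3)c(OC)c2)oc2cc(O)cc(O)c2c1=O | intermediate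
19 | 2-[4-(benzyloxy)-3-methoxyphenyl]-3,5,7-trihydroxy-4H-chromen-4-one (4′-O-benzylisorhamnetin) | COc1cc(-c2oc3cc(O)cc(O)c3c(=O)c2O)ccc1OCc1ccccc1 | intermediate
20 | 2-[4-(benzyloxy)-3-methoxyphenyl]-5-hydroxy-4-oxo-4H-chromene-3,7-diyl bis(hydrogen sulfate) | COc1cc(-c2oc3cc(OS(=O)(=O)O)cc(O)c3c(=O)c2OS(=O)(=O)O)ccc1OCc1ccccc1 | intermediate
21 | isorhamnetin 3,7-di-O-sulfate | COc1cc(-c2oc3cc(OS(=O)(=O)O)cc(O)c3c(=O)c2OS(=O)(=O)O)ccc1O | target

**Summary**

Total step count: 11. Longest linear sequence: 10 steps (steps 1–5 and 7–11, from kojic acid 1); step 6 is a one-step side branch.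

**Steps most likely to fail**

1. Step 7. The light may be taken up by the 2-aryl-4-pyranone chromophore instead of the diazo group, leading to photoisomerisation of the pyranone or carbene-derived products rather than clean Wolff rearrangement; the ketene may also dimerise before it meets the alkyne. The fallback generates the same ketene without light. It sets out from diazoketone 8 and comes back at 17. Compound 8 is rearranged in the dark with catalytic PhCO2Ag and NEt3 in THF/H2O (Arndt–Eistert homologation) to [6-[4-(benzyloxy)-3-methoxyphenyl]-5-(methoxymethoxy)-4-oxo-4H-pyran-2-yl]acetic acid F1, kept cold because it is a vinylogous β-keto acid. 1-Chloro-N,N,2-trimethylpropenylamine converts F1 under neutral conditions into [6-[4-(benzyloxy)-3-methoxyphenyl]-5-(methoxymethoxy)-4-oxo-4H-pyran-2-yl]acetyl chloride F2. Slow addition of NEt3 to F2 and 13 in toluene at room temperature releases ketene 14 by dehydrochlorination, a known way to make cyclobutenones and resorcinols from acid chlorides and siloxyalkynes; 14 is trapped as 15, and heating to 80 °C takes 15 through 16 to 17.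

2. Step 6. Monolithium acetylide may disproportionate to insoluble dilithium carbide on warming before oxygen transfer takes place, and the parent ynolate may be silylated at carbon to give the silylketene, or the volatile product may be lost on isolation. The fallback replaces the ynolate-derived alkyne by an alkynyl ether made by elimination. It sets out from diazoketone 8 and comes back at triol 19. tert-Butoxyacetylene F3, a known compound made by NaNH2 dehydrobromination of (Z)-1-bromo-2-tert-butoxyethene in liquid NH3, takes the place of 13 under the conditions of step 7. Ketene 14 should add to it with the same regiochemistry to give 4-[6-[4-(benzyloxy)-3-methoxyphenyl]-5-(methoxymethoxy)-4-oxo-4H-pyran-2-yl]-3-tert-butoxycyclobut-2-en-1-one F4. Excess F3 is removed under vacuum before heating, and 4π opening to the tert-butoxy dienylketene F5 and 6π closure give 2-[4-(benzyloxy)-3-methoxyphenyl]-7-tert-butoxy-5-hydroxy-3-(methoxymethoxy)-4H-chromen-4-one F6. Trifluoroacetic acid in wet CH2Cl2 then cleaves the aryl tert-butyl ether and the MOM acetal in one operation to give 19, so steps 8 and 9 are not needed.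

3. Step 10. Sulfation may stop at the 7-monosulfate because the 3-OH is hindered and weakly chelated, or may run on to the 5-OH, giving mixtures of polar salts that are hard to separate. The fallback installs the sulfates as neutral, chromatographable diesters. It sets out from triol 19 and comes back at 20. Treatment of 19 with 2,2,2-trichloroethyl chlorosulfate (2.2 equiv), NEt3 and DMAP in THF should give 2-[4-(benzyloxy)-3-methoxyphenyl]-5-hydroxy-4-oxo-4H-chromene-3,7-diyl bis(2,2,2-trichloroethyl sulfate) F7, which is purified on silica. Zn dust and HCO2NH4 in MeOH then remove both trichloroethyl groups by reductive β-elimination and give 20, which goes on to step 11.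

Further compounds
F1 | step 7 | [6-[4-(benzyloxy)-3-methoxyphenyl]-5-(methoxymethoxy)-4-oxo-4H-pyran-2-yl]acetic acid | OC(=O)Cc1cc(=O)c(OCOC)c(-c2ccc(OCc3ccccc3)c(OC)c2)o1
F2 | step 7 | [6-[4-(benzyloxy)-3-methoxyphenyl]-5-(methoxymethoxy)-4-oxo-4H-pyran-2-yl]acetyl chloride | ClC(=O)Cc1cc(=O)c(OCOC)c(-c2ccc(OCc3ccccc3)c(OC)c2)o1
F3 | step 6 | tert-butoxyacetylene | C#COC(C)(C)C
F4 | step 6 | 4-[6-[4-(benzyloxy)-3-methoxyphenyl]-5-(methoxymethoxy)-4-oxo-4H-pyran-2-yl]-3-tert-butoxycyclobut-2-en-1-one (racemic) | O=C1C=C(OC(C)(C)C)C1c1cc(=O)c(OCOC)c(-c2ccc(OCc3ccccc3)c(OC)c2)o1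
F5 | step 6 | 4-[6-[4-(benzyloxy)-3-methoxyphenyl]-5-(methoxymethoxy)-4-oxo-4H-pyran-2-yl]-3-tert-butoxybuta-1,3-dien-1-one (ketene and pyranone on the same side) | O=C=C/C(OC(C)(C)C)=C\c1cc(=O)c(OCOC)c(-c2ccc(OCc3ccccc3)c(OC)c2)o1
F6 | step 6 | 2-[4-(benzyloxy)-3-methoxyphenyl]-7-tert-butoxy-5-hydroxy-3-(methoxymethoxy)-4H-chromen-4-one | COCOc1c(-c2ccc(OCc3ccccc3)c(OC)c2)oc2cc(OC(C)(C)C)cc(O)c2c1=O
F7 | step 10 | 2-[4-(benzyloxy)-3-methoxyphenyl]-5-hydroxy-4-oxo-4H-chromene-3,7-diyl bis(2,2,2-trichloroethyl sulfate) | COc1cc(-c2oc3cc(OS(=O)(=O)OCC(Cl)(Cl)Cl)cc(O)c3c(=O)c2OS(=O)(=O)OCC(Cl)(Cl)Cl)ccc1OCc1ccccc1
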